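## Retrosynthetic overview

1. Target 13 ⇐ protected adduct 12 by one basic, acid-free removal of four allyl ethers and two acetates (no ring formed).
2. 12 ⇐ endo Diels–Alder reaction (cyclohexene ring; C3, C4 and C5 set in one event) of chromene chalcone 11, held as a chiral spiroborate chelate, with dienyl chalcone 10.
3. 11 and 10 ⇐ the same monomer 7, the hydrate of the ortho-quinone methide that prenyl oxidation would give in the plant. With free phenols it closes by oxa-6π electrocyclisation (pyran ring); with acetylated phenols it loses a methyl proton (1,3-diene).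
4. 7 ⇐ Claisen–Schmidt condensation of ketone 6 with aldehyde 2; 6 ⇐ Heck coupling of iodide 4 with 5; 4 ⇐ 3; 2 ⇐ 1.
5. Ring order: the aromatic rings are bought; the pyran ring forms first and the cyclohexene ring second, both in the flask of step 6.

Numbering used for the cyclohexene: C1 (C–CH3), C2 (=CH), C3 (aryl of the diene half), C4 (aroyl), C5 (2,4-dioxygenated phenyl), C6 (CH2). The target and 12 are 3S,4R,5S, that is 3,4-cis and 4,5-trans (endo-type adduct).

The VANOL borate has to open the enone face that gives 4R,5S; the sense of induction is to be established on the first run.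

## Route

Step 1
Reactants: 1 2,4-dihydroxybenzaldehyde
Product: 2 2,4-bis(allyloxy)benzaldehyde
Conditions: allyl bromide (2.5 equiv), K2CO3, DMF, 60 °C
Reagents that add atoms: allyl bromide, C=CCBr
Why: Williamson ether synthesis (SN2 on both phenoxides, heat forcing the hydrogen-bonded 2-OH); allyl ethers survive KOH and the borate and leave at the end without acid.

Step 2
Reactants: 3 2,4-dihydroxyacetophenone
Product: 4 1-(2,4-dihydroxy-3-iodophenyl)ethan-1-one
Conditions: I2 (0.4 equiv), HIO3 (0.2 equiv), EtOH–H2O, rt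
Reagents that add atoms: iodine, II; iodic acid, OI(=O)=O
Why: electrophilic aromatic iodination with HIO3 as in-flask oxidant, which under these conditions goes to C3, the carbon ortho to both hydroxyls.

Step 3
Reactants: 4 1-(2,4-dihydroxy-3-iodophenyl)ethan-1-one; 5 2-methylbut-3-en-2-ol (3 equiv)
Product: 6 1-{2,4-dihydroxy-3-[(1E)-3-hydroxy-3-methylbut-1-en-1-yl]phenyl}ethan-1-one
Conditions: Pd(OAc)2 (5 mol %), n-Bu4NCl, NaHCO3, DMF, 80 °C
Reagents that add atoms: none
Why: Mizoroki–Heck reaction in which aryl–Pd adds to the terminal CH2 and β-hydride elimination is possible only toward the benzylic carbon (the carbinol carbon has no hydrogen), giving the E-alkene, while the basic medium keeps the tertiary alcohol from ionising toward the pyran.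

Step 4
Reactants: 6 1-{2,4-dihydroxy-3-[(1E)-3-hydroxy-3-methylbut-1-en-1-yl]phenyl}ethan-1-one; 2 2,4-bis(allyloxy)benzaldehyde (1.1 equiv)
Product: 7 (2E)-3-[2,4-bis(allyloxy)phenyl]-1-{2,4-dihydroxy-3-[(1E)-3-hydroxy-3-methylbut-1-en-1-yl]phenyl}prop-2-en-1-one
Conditions: KOH (50% aq.), EtOH, rt, 48 h; cold NH4Cl/AcOH work-up to pH 6; Et3N-washed silica
Reagents that add atoms: none
Why: Claisen–Schmidt condensation (aldol addition, then E1cB loss of water) gives the E-enone; the phenoxides only slow enolisation, and the allyl ethers, the E-alkene and the tertiary alcohol are inert to cold KOH.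

Step 5
Reactants: 7 monomer chalcone (the portion destined to become the diene)
Product: 10 (2E)-3-[2,4-bis(allyloxy)phenyl]-1-{2,4-diacetoxy-3-[(1E)-3-methylbuta-1,3-dien-1-yl]phenyl}prop-2-en-1-one, via phenol diacetate 8 (not isolated), via tertiary mesylate 9 (not isolated)
Conditions: Ac2O (2.2 equiv), Et3N, DMAP (5 mol %), CH2Cl2, 0 °C, 1 h; then MsCl (1.5 equiv), Et3N, 0 °C→rt
Reagents that add atoms: acetic anhydride, CC(=O)OC(C)=O; methanesulfonyl chloride, CS(=O)(=O)Cl (its atoms stay only in intermediate 9)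
Why: DMAP-catalysed O-acetylation removes both phenol nucleophiles, so the tertiary allylic mesylate formed next can only eliminate toward a methyl group (E1/E2 dehydration, Et3N as base) to give the (E)-3-methylbuta-1,3-dienyl unit with the alkene geometry of step 3 untouched.

Step 6
Reactants: 7 monomer chalcone (1.0 equiv, the portion destined to become the dienophile); 10 dienyl chalcone diacetate (1.5 equiv)
Product: 12 (2E)-1-{2,4-diacetoxy-3-[(1S,5S,6R)-5-[2,4-bis(allyloxy)phenyl]-6-(5-hydroxy-2,2-dimethyl-2H-chromene-6-carbonyl)-3-methylcyclohex-2-en-1-yl]phenyl}-3-[2,4-bis(allyloxy)phenyl]prop-2-en-1-one, via chromene chalcone 11 (not isolated)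
Conditions: 7, Amberlyst 15 (dry), 4 Å MS, PhCF3, 40 °C, filtered under Ar; then B(OPh)3 (1.2 equiv), VANOL (1.2 equiv, used as whichever enantiomer delivers (3S,4R,5S)-12), 4 Å MS, rt, 1 h; then 10, rt→40 °C, 48 h; aq. NaHCO3; chromatography (removes the exo diastereomer, returns the ligand)
Reagents that add atoms: none
Why: acid ionises the tertiary allylic alcohol of 7 to the ortho-quinone methide, which closes by oxa-6π electrocyclisation onto the non-chelated 4'-oxygen to give 11, whose chelated 2'-hydroxy ketone then forms a chiral spiroborate that leaves one enone face open to diene 10 in an endo Diels–Alder reaction, so that C4 (R) and C5 (S) come from the face selection with retention of the E-enone (4,5-trans) and C3 (S) from the endo, aroyl-under-diene transition state (3,4-cis), while 10, lacking a free 2'-OH, cannot be activated as a dienophile.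

Step 7
Reactants: 12 protected endo adduct
Product: 13 target, (2E)-1-{3-[(1S,5S,6R)-5-(2,4-dihydroxyphenyl)-6-(5-hydroxy-2,2-dimethyl-2H-chromene-6-carbonyl)-3-methylcyclohex-2-en-1-yl]-2,4-dihydroxyphenyl}-3-(2,4-dihydroxyphenyl)prop-2-en-1-one
Conditions: Pd(PPh3)4 (10 mol %), K2CO3, MeOH–THF (degassed), rt; then pH 6 phosphate buffer
Reagents that add atoms: none
Why: Tsuji–Trost-type π-allyl transfer of the four allyl groups to methoxide on zerovalent palladium, together with methanolysis of the two aryl acetates, frees all six phenols in one acid-free operation, so the cis,trans adduct cannot ketalise and no stereocentre is touched (the phenoxide ortho to the C4 ketone suppresses enolisation at C4).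

## Compound list

1 | 2,4-dihydroxybenzaldehyde | O=Cc1ccc(O)cc1O | starting material
2 | 2,4-bis(allyloxy)benzaldehyde | O=Cc1ccc(OCC=C)cc1OCC=C | intermediate
3 | 2,4-dihydroxyacetophenone | CC(=O)c1ccc(O)cc1O | starting material
4 | 1-(2,4-dihydroxy-3-iodophenyl)ethan-1-one | CC(=O)c1ccc(O)c(I)c1O | intermediate
5 | 2-methylbut-3-en-2-ol | CC(C)(O)C=C | starting material
6 | 1-{2,4-dihydroxy-3-[(1E)-3-hydroxy-3-methylbut-1-en-1-yl]phenyl}ethan-1-one | CC(=O)c1ccc(O)c(/C=C/C(C)(C)O)c1O | intermediate
7 | (2E)-3-[2,4-bis(allyloxy)phenyl]-1-{2,4-dihydroxy-3-[(1E)-3-hydroxy-3-methylbut-1-en-1-yl]phenyl}prop-2-en-1-one (monomer) | CC(C)(O)/C=C/c1c(O)ccc(C(=O)/C=C/c2ccc(OCC=C)cc2OCC=C)c1O | intermediate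
8 | 2',4'-di-O-acetate of 7, tertiary alcohol free (not isolated) | CC(C)(O)/C=C/c1c(OC(C)=O)ccc(C(=O)/C=C/c2ccc(OCC=C)cc2OCC=C)c1OC(C)=O | intermediate
9 | tertiary methanesulfonate of 8 (not isolated) | CC(C)(OS(C)(=O)=O)/C=C/c1c(OC(C)=O)ccc(C(=O)/C=C/c2ccc(OCC=C)cc2OCC=C)c1OC(C)=O | intermediate
10 | (2E)-3-[2,4-bis(allyloxy)phenyl]-1-{2,4-diacetoxy-3-[(1E)-3-methylbuta-1,3-dien-1-yl]phenyl}prop-2-en-1-one (diene) | CC(=C)/C=C/c1c(OC(C)=O)ccc(C(=O)/C=C/c2ccc(OCC=C)cc2OCC=C)c1OC(C)=O | intermediate
11 | (2E)-3-[2,4-bis(allyloxy)phenyl]-1-(5-hydroxy-2,2-dimethyl-2H-chromen-6-yl)prop-2-en-1-one (dienophile, not isolated) | CC1(C)C=Cc2c(O1)ccc(C(=O)/C=C/c1ccc(OCC=C)cc1OCC=C)c2O | intermediate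
12 | protected endo adduct, 3S,4R,5S (3,4-cis, 4,5-trans): the target with four allyl ethers on the two 2,4-dioxygenated phenyl rings and two acetates on the ring that carries the cyclohexene | CC1=C[C@H](c2c(OC(C)=O)ccc(C(=O)/C=C/c3ccc(OCC=C)cc3OCC=C)c2OC(C)=O)[C@H](C(=O)c2ccc3c(c2O)C=CC(C)(C)O3)[C@@H](c2ccc(OCC=C)cc2OCC=C)C1 | intermediate
13 | CNP0115975.1, 3S,4R,5S | CC1=C[C@H](c2c(O)ccc(C(=O)/C=C/c3ccc(O)cc3O)c2O)[C@H](C(=O)c2ccc3c(c2O)C=CC(C)(C)O3)[C@@H](c2ccc(O)cc2O)C1 | target

## Step count and risks

Total step count: 7. Longest linear sequence: 6 steps (3 → 4 → 6 → 7 → 10 → 12 → 13, steps 2 to 7); step 1 is a one-step side branch.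

The three steps most likely to fail:

- **Step 6.** The endo/exo ratio of borate-mediated cycloadditions of this kind is often near 1:1, the face selectivity with a chromene-bearing chalcone is untested, and traces of acid or water from the first stage can destroy the borate. Fallback: setting out from 7 and 10, 7 is cyclised as in step 6 but chromene chalcone 11 is isolated. 11 and 10 are then heated with Ag nanoparticles on SiO2 (zerovalent silver) in CH2Cl2 at 50 °C, an electron-transfer catalysis that needs the free 2'-hydroxyl of 11 and favours the endo mode. This gives the racemic endo adduct, that is 12 together with its (3R,4S,5R) mirror image F1. Preparative HPLC on an amylose tris(3,5-dimethylphenylcarbamate) phase separates the two, and the route is rejoined at 12.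

- **Step 5.** The allyl cation from mesylate 9 can be captured by the neighbouring acetoxy group, which would give the pyran with loss of acetyl, and diene 10 can oligomerise. Fallback: setting out from 4, the diene is brought in ready-made instead of being made by dehydration. Hydroboration of 2-methylbut-1-en-3-yne with pinacolborane (Cp2Zr(H)Cl, 5 mol %) gives (E)-4,4,5,5-tetramethyl-2-(3-methylbuta-1,3-dien-1-yl)-1,3,2-dioxaborolane F2. Suzuki–Miyaura coupling of F2 with 4 (Pd(PPh3)4, K2CO3, dioxane–H2O, 80 °C) gives 1-{2,4-dihydroxy-3-[(1E)-3-methylbuta-1,3-dien-1-yl]phenyl}ethan-1-one F3. Claisen–Schmidt condensation of F3 with 2 (KOH, EtOH) gives the free dienyl chalcone F4, and Ac2O/Et3N/DMAP returns to the route at 10.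

- **Step 3.** The iodide sits between two free hydroxyls, so oxidative addition is slow, protodeiodination can compete, and the product may close early to the pyran. Fallback: setting out from 4, the Heck reaction is replaced by a cross-coupling with a preformed E-alkenylboron partner. Hydroboration of 2-methylbut-3-yn-2-ol with pinacolborane (Cp2Zr(H)Cl, 5 mol %) gives (E)-2-methyl-4-(4,4,5,5-tetramethyl-1,3,2-dioxaborolan-2-yl)but-3-en-2-ol F5. Suzuki–Miyaura coupling of F5 with 4 (Pd(PPh3)4, K2CO3, dioxane–H2O, 70 °C) returns to the route at 6.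

## Further compounds

F1 | step 6 | (3R,4S,5R) mirror image of 12 | CC1=C[C@@H](c2c(OC(C)=O)ccc(C(=O)/C=C/c3ccc(OCC=C)cc3OCC=C)c2OC(C)=O)[C@@H](C(=O)c2ccc3c(c2O)C=CC(C)(C)O3)[C@H](c2ccc(OCC=C)cc2OCC=C)C1
F2 | step 5 | (E)-4,4,5,5-tetramethyl-2-(3-methylbuta-1,3-dien-1-yl)-1,3,2-dioxaborolane | CC(=C)/C=C/B1OC(C)(C)C(C)(C)O1
F3 | step 5 | 1-{2,4-dihydroxy-3-[(1E)-3-methylbuta-1,3-dien-1-yl]phenyl}ethan-1-one | CC(=O)c1ccc(O)c(/C=C/C(C)=C)c1O
F4 | step 5 | (2E)-3-[2,4-bis(allyloxy)phenyl]-1-{2,4-dihydroxy-3-[(1E)-3-methylbuta-1,3-dien-1-yl]phenyl}prop-2-en-1-one | CC(=C)/C=C/c1c(O)ccc(C(=O)/C=C/c2ccc(OCC=C)cc2OCC=C)c1O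
F5 | step 3 | (E)-2-methyl-4-(4,4,5,5-tetramethyl-1,3,2-dioxaborolan-2-yl)but-3-en-2-ol | CC(C)(O)/C=C/B1OC(C)(C)C(C)(C)O1
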